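**Retrosynthetic overview**
1. Target 19 comes from global O-debenzylation of hexabenzyl ether 18; ring A needs no protection because it is made last.
2. Ring A is built de novo on the ring B oxygen: 18 from diester 16 by ester hydrolysis and decarboxylation; 16 from a crossed Claisen C–C bond formation between aryloxymalonate 13 and diethyl 3-oxopentanedioate 14, followed by Dieckmann closure and aromatisation.
3. 13 from phenol 11 and diethyl chloromalonate 12; 11 from Ullmann C–O coupling of ring B phenol 9 with ring C bromide 3, a MOM group marking the oxygen reserved for ring A.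
4. 9 from 3,4,5-tris(benzyloxy)phenol 4 by ortho-formylation, MOM protection and Baeyer–Villiger oxidation; 3 and 4 both from 5-bromo-1,2,3-trimethoxybenzene 1.
5. Ring order: rings C and B start as arenes and are joined first (C–O–B); ring A is formed last.

Assumption: the target has no stereocentre and no stereogenic axis (it is achiral), so no stereocontrol is needed and no SMILES carries stereodescriptors.

**Route**

Step 1
Reactants: 1 5-bromo-1,2,3-trimethoxybenzene
Product: 2 5-bromobenzene-1,2,3-triol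
Conditions: BBr3 (3.5 equiv), CH2Cl2, −78 °C → rt; then H2O
Reagents that add atoms: none
Why: Lewis-acid ether cleavage with BBr3 removes all three aryl methyl ethers and leaves the aryl bromide untouched.

Step 2
Reactants: 2 5-bromobenzene-1,2,3-triol
Product: 3 1,2,3-tris(benzyloxy)-5-bromobenzene
Conditions: BnBr (3.5 equiv), K2CO3, DMF, 60 °C, N2
Reagents that add atoms: benzyl bromide, BrCc1ccccc1
Why: Williamson etherification of the three phenoxides gives the benzyl ethers that survive every later step and fall off together at the end.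

Step 3
Reactants: 3 1,2,3-tris(benzyloxy)-5-bromobenzene
Product: 4 3,4,5-tris(benzyloxy)phenol
Conditions: Pd2(dba)3 (2 mol%), tBuXPhos (8 mol%), KOH (3 equiv), 1,4-dioxane/H2O 1:1, 100 °C; then 1 M HCl
Reagents that add atoms: potassium hydroxide, [K+].[OH-]
Why: Palladium-catalysed C–O coupling of an aryl bromide with hydroxide (Buchwald hydroxylation) is general for electron-rich bromides and tolerates benzyl ethers.

Step 4
Reactants: 4 3,4,5-tris(benzyloxy)phenol
Product: 6 2,3,4-tris(benzyloxy)-6-hydroxybenzaldehyde, via salicyl alcohol 5 (not isolated)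
Conditions: MgCl2 (2 equiv), Et3N (4 equiv), (CH2O)n (6 equiv), MeCN, reflux; then 1 M HCl
Reagents that add atoms: paraformaldehyde (formaldehyde), C=O
Why: Casnati–Skattebøl ortho-formylation delivers formaldehyde through the magnesium phenoxide only ortho to OH (the two ortho sites are equivalent), and the hydroxymethyl intermediate is oxidised in the flask by a second formaldehyde through hydride transfer.

Step 5
Reactants: 6 2,3,4-tris(benzyloxy)-6-hydroxybenzaldehyde
Product: 7 2,3,4-tris(benzyloxy)-6-(methoxymethoxy)benzaldehyde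
Conditions: NaH (1.3 equiv), DMF, 0 °C; MOMCl (1.3 equiv), 0 °C → rt
Reagents that add atoms: chloromethyl methyl ether, COCCl
Why: O-alkylation of the sodium phenoxide (Williamson type) overcomes the chelated OH and installs an acetal that cannot migrate to the neighbouring oxygen and is orthogonal to benzyl.

Step 6
Reactants: 7 2,3,4-tris(benzyloxy)-6-(methoxymethoxy)benzaldehyde
Product: 9 2,3,4-tris(benzyloxy)-6-(methoxymethoxy)phenol, via aryl formate 8 (not isolated)
Conditions: mCPBA (1.3 equiv), CH2Cl2, 0 °C → rt; aq. NaHCO3/Na2S2O3 wash; then K2CO3 (cat.), MeOH, rt, Ar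
Reagents that add atoms: mCPBA, OOC(=O)c1cccc(Cl)c1
Why: Baeyer–Villiger oxidation of the electron-rich 2,6-dialkoxybenzaldehyde proceeds by aryl migration to the formate, which mild methanolysis cleaves to the phenol.

Step 7
Reactants: 9 2,3,4-tris(benzyloxy)-6-(methoxymethoxy)phenol; 3 1,2,3-tris(benzyloxy)-5-bromobenzene (1.3 equiv)
Product: 10 1,2,3-tris(benzyloxy)-5-(methoxymethoxy)-4-[3,4,5-tris(benzyloxy)phenoxy]benzene
Conditions: CuI (10 mol%), picolinic acid (20 mol%), K3PO4 (2 equiv), degassed DMSO, 100 °C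
Reagents that add atoms: none
Why: Ullmann diaryl ether coupling under CuI/picolinic acid conditions accepts di-ortho-substituted phenols when the aryl bromide has both ortho positions free, as here.

Step 8
Reactants: 10 1,2,3-tris(benzyloxy)-5-(methoxymethoxy)-4-[3,4,5-tris(benzyloxy)phenoxy]benzene
Product: 11 3,4,5-tris(benzyloxy)-2-[3,4,5-tris(benzyloxy)phenoxy]phenol
Conditions: conc. HCl (5 equiv), MeOH/THF 1:1, 50 °C
Reagents that add atoms: none
Why: Acid-catalysed acetal cleavage removes only the MOM group, since benzyl and diaryl ethers are inert to dilute HCl in methanol.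

Step 9
Reactants: 11 3,4,5-tris(benzyloxy)-2-[3,4,5-tris(benzyloxy)phenoxy]phenol; 12 diethyl 2-chloropropanedioate (1.2 equiv)
Product: 13 diethyl 2-{3,4,5-tris(benzyloxy)-2-[3,4,5-tris(benzyloxy)phenoxy]phenoxy}propanedioate
Conditions: K2CO3 (2 equiv), acetone, 55 °C
Reagents that add atoms: none
Why: SN2 O-alkylation of the phenoxide with the α-chloromalonate (Williamson type) forms the future ring A C–O bond at an sp3 carbon, avoiding a hindered aryl–O coupling, and the chloride is used because it does not halogenate the phenoxide.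

Step 10
Reactants: 13 diethyl 2-{3,4,5-tris(benzyloxy)-2-[3,4,5-tris(benzyloxy)phenoxy]phenoxy}propanedioate; 14 diethyl 3-oxopentanedioate (2 equiv, added slowly)
Product: 16 diethyl 2,4,6-trihydroxy-5-{3,4,5-tris(benzyloxy)-2-[3,4,5-tris(benzyloxy)phenoxy]phenoxy}benzene-1,3-dicarboxylate, via acyclic Claisen adduct 15 (not isolated)
Conditions: NaOEt (3 equiv), EtOH, reflux; then EtOH distilled off from toluene, 110 °C; 1 M HCl
Reagents that add atoms: none
Why: In a crossed Claisen condensation the sodium enolate of 14 attacks an ester carbonyl of 13, and the tricarbonyl adduct closes by Dieckmann condensation and tautomerises to the aromatic triol, whose phenoxide salt is the thermodynamic sink (no stereocentre is formed).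

Step 11
Reactants: 16 diethyl 2,4,6-trihydroxy-5-{3,4,5-tris(benzyloxy)-2-[3,4,5-tris(benzyloxy)phenoxy]phenoxy}benzene-1,3-dicarboxylate
Product: 18 2-{3,4,5-tris(benzyloxy)-2-[3,4,5-tris(benzyloxy)phenoxy]phenoxy}benzene-1,3,5-triol, via dicarboxylic acid 17 (not isolated)
Conditions: KOH (10 equiv), degassed EtOH/H2O 1:1, reflux, Ar; then 2 M HCl to pH 2, 60 °C
Reagents that add atoms: none
Why: Saponification followed by decarboxylation is facile for phloroglucinol carboxylic acids because they react as vinylogous β-keto acids, while benzyl and diaryl ethers are stable to alkali.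

Step 12
Reactants: 18 2-{3,4,5-tris(benzyloxy)-2-[3,4,5-tris(benzyloxy)phenoxy]phenoxy}benzene-1,3,5-triol
Product: 19 2-[3,4,5-trihydroxy-2-(3,4,5-trihydroxyphenoxy)phenoxy]benzene-1,3,5-triol (target)
Conditions: H2 (1 atm), 10% Pd/C, THF/MeOH 1:1, rt; filtration and concentration under Ar
Reagents that add atoms: none
Why: Catalytic hydrogenolysis cleaves all six benzyl ethers under neutral conditions that do not touch diaryl ethers or the oxidation-prone polyphenol.

**Compound list**
1 | 5-bromo-1,2,3-trimethoxybenzene | COc1cc(Br)cc(OC)c1OC | starting material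
2 | 5-bromobenzene-1,2,3-triol | Oc1cc(Br)cc(O)c1O | intermediate
3 | 1,2,3-tris(benzyloxy)-5-bromobenzene | Brc1cc(OCc2ccccc2)c(OCc2ccccc2)c(OCc2ccccc2)c1 | intermediate
4 | 3,4,5-tris(benzyloxy)phenol | Oc1cc(OCc2ccccc2)c(OCc2ccccc2)c(OCc2ccccc2)c1 | intermediate
5 | 3,4,5-tris(benzyloxy)-2-(hydroxymethyl)phenol (formed as its magnesium salt) | OCc1c(O)cc(OCc2ccccc2)c(OCc2ccccc2)c1OCc2ccccc2 | intermediate (not isolated)
6 | 2,3,4-tris(benzyloxy)-6-hydroxybenzaldehyde | O=Cc1c(O)cc(OCc2ccccc2)c(OCc2ccccc2)c1OCc2ccccc2 | intermediate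
7 | 2,3,4-tris(benzyloxy)-6-(methoxymethoxy)benzaldehyde | O=Cc1c(OCOC)cc(OCc2ccccc2)c(OCc2ccccc2)c1OCc2ccccc2 | intermediate
8 | 2,3,4-tris(benzyloxy)-6-(methoxymethoxy)phenyl formate | O=COc1c(OCOC)cc(OCc2ccccc2)c(OCc2ccccc2)c1OCc2ccccc2 | intermediate (not isolated)
9 | 2,3,4-tris(benzyloxy)-6-(methoxymethoxy)phenol | Oc1c(OCOC)cc(OCc2ccccc2)c(OCc2ccccc2)c1OCc2ccccc2 | intermediate
10 | 1,2,3-tris(benzyloxy)-5-(methoxymethoxy)-4-[3,4,5-tris(benzyloxy)phenoxy]benzene | COCOc1cc(OCc2ccccc2)c(OCc2ccccc2)c(OCc2ccccc2)c1Oc3cc(OCc2ccccc2)c(OCc2ccccc2)c(OCc2ccccc2)c3 | intermediate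
11 | 3,4,5-tris(benzyloxy)-2-[3,4,5-tris(benzyloxy)phenoxy]phenol | Oc1cc(OCc2ccccc2)c(OCc2ccccc2)c(OCc2ccccc2)c1Oc3cc(OCc2ccccc2)c(OCc2ccccc2)c(OCc2ccccc2)c3 | intermediate
12 | diethyl 2-chloropropanedioate (diethyl chloromalonate) | CCOC(=O)C(Cl)C(=O)OCC | starting material
13 | diethyl 2-{3,4,5-tris(benzyloxy)-2-[3,4,5-tris(benzyloxy)phenoxy]phenoxy}propanedioate | CCOC(=O)C(Oc1cc(OCc2ccccc2)c(OCc2ccccc2)c(OCc2ccccc2)c1Oc3cc(OCc2ccccc2)c(OCc2ccccc2)c(OCc2ccccc2)c3)C(=O)OCC | intermediate
14 | diethyl 3-oxopentanedioate (diethyl acetonedicarboxylate) | CCOC(=O)CC(=O)CC(=O)OCC | starting material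
15 | triethyl 1-{3,4,5-tris(benzyloxy)-2-[3,4,5-tris(benzyloxy)phenoxy]phenoxy}-2,4-dioxopentane-1,3,5-tricarboxylate (enolised mixture, no defined stereochemistry) | CCOC(=O)CC(=O)C(C(=O)OCC)C(=O)C(Oc1cc(OCc2ccccc2)c(OCc2ccccc2)c(OCc2ccccc2)c1Oc3cc(OCc2ccccc2)c(OCc2ccccc2)c(OCc2ccccc2)c3)C(=O)OCC | intermediate (not isolated)
16 | diethyl 2,4,6-trihydroxy-5-{3,4,5-tris(benzyloxy)-2-[3,4,5-tris(benzyloxy)phenoxy]phenoxy}benzene-1,3-dicarboxylate | CCOC(=O)c1c(O)c(C(=O)OCC)c(O)c(Oc3cc(OCc2ccccc2)c(OCc2ccccc2)c(OCc2ccccc2)c3Oc4cc(OCc2ccccc2)c(OCc2ccccc2)c(OCc2ccccc2)c4)c1O | intermediate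
17 | 2,4,6-trihydroxy-5-{3,4,5-tris(benzyloxy)-2-[3,4,5-tris(benzyloxy)phenoxy]phenoxy}benzene-1,3-dicarboxylic acid | OC(=O)c1c(O)c(C(=O)O)c(O)c(Oc3cc(OCc2ccccc2)c(OCc2ccccc2)c(OCc2ccccc2)c3Oc4cc(OCc2ccccc2)c(OCc2ccccc2)c(OCc2ccccc2)c4)c1O | intermediate (not isolated)
18 | 2-{3,4,5-tris(benzyloxy)-2-[3,4,5-tris(benzyloxy)phenoxy]phenoxy}benzene-1,3,5-triol | Oc1cc(O)c(Oc3cc(OCc2ccccc2)c(OCc2ccccc2)c(OCc2ccccc2)c3Oc4cc(OCc2ccccc2)c(OCc2ccccc2)c(OCc2ccccc2)c4)c(O)c1 | intermediate
19 | 2-[3,4,5-trihydroxy-2-(3,4,5-trihydroxyphenoxy)phenoxy]benzene-1,3,5-triol (achiral) | Oc1cc(O)c(Oc2cc(O)c(O)c(O)c2Oc2cc(O)c(O)c(O)c2)c(O)c1 | target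

**Totals and risks**
Total step count: 12. Longest linear sequence: 12 steps (1 → 19; bromide 3 is used twice, as the precursor of 4 and as the ring C partner in step 7).

Three steps most likely to fail:

1. Step 10 (Claisen/Dieckmann annulation). The α-substituted malonate 13 is a sluggish acyl donor and 14 can self-condense; slow addition of excess 14 is the first countermeasure. Fallback: setting out from 13, one ester is saponified selectively (KOH 1.0 equiv, EtOH, 0 °C, then cold dilute HCl) to the malonic half-ester F1. This is converted with (COCl)2 and catalytic DMF in CH2Cl2 at 0 °C into the acid chloride F2. F2 C-acylates 14 under soft enolisation (MgCl2, pyridine, CH2Cl2, 0 °C → rt), so the intermolecular C–C bond is made with a far stronger electrophile. The fallback comes back to the route at 15, now isolated, which is closed to 16 in a separate Dieckmann step (NaOEt, EtOH, reflux).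

2. Step 7 (Ullmann coupling of the di-ortho-substituted, easily oxidised phenol 9). Fallback: setting out from 3, bromine–lithium exchange (n-BuLi, THF, −78 °C), B(OiPr)3 and aqueous HCl give [3,4,5-tris(benzyloxy)phenyl]boronic acid F3. F3 is coupled with 9 in a room-temperature Chan–Lam–Evans oxidative etherification (Cu(OAc)2, pyridine, 4 Å molecular sieves, CH2Cl2, air), which tolerates di-ortho-substituted phenols. It comes back to the route at 10.

3. Step 11 (saponification of doubly chelated esters in hot alkali with an air-sensitive phloroglucinol). Fallback: setting out from 16, the order of the last two operations is reversed. Hydrogenolysis (H2, Pd/C, THF/EtOH, rt) first gives the hexahydroxy diester F4, diethyl 2,4,6-trihydroxy-5-[3,4,5-trihydroxy-2-(3,4,5-trihydroxyphenoxy)phenoxy]benzene-1,3-dicarboxylate. Its esters are then removed in acid, where free polyphenols are stable (degassed 3 M HCl, dioxane/H2O, reflux, Ar; hydrolysis and protodecarboxylation). It comes back to the route at 19.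

**Further compounds**
F1 | step 10 | 3-ethoxy-3-oxo-2-{3,4,5-tris(benzyloxy)-2-[3,4,5-tris(benzyloxy)phenoxy]phenoxy}propanoic acid (racemic) | CCOC(=O)C(Oc1cc(OCc2ccccc2)c(OCc2ccccc2)c(OCc2ccccc2)c1Oc3cc(OCc2ccccc2)c(OCc2ccccc2)c(OCc2ccccc2)c3)C(=O)O
F2 | step 10 | ethyl 3-chloro-3-oxo-2-{3,4,5-tris(benzyloxy)-2-[3,4,5-tris(benzyloxy)phenoxy]phenoxy}propanoate (racemic) | CCOC(=O)C(Oc1cc(OCc2ccccc2)c(OCc2ccccc2)c(OCc2ccccc2)c1Oc3cc(OCc2ccccc2)c(OCc2ccccc2)c(OCc2ccccc2)c3)C(=O)Cl
F3 | step 7 | [3,4,5-tris(benzyloxy)phenyl]boronic acid | OB(O)c1cc(OCc2ccccc2)c(OCc2ccccc2)c(OCc2ccccc2)c1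
F4 | step 11 | diethyl 2,4,6-trihydroxy-5-[3,4,5-trihydroxy-2-(3,4,5-trihydroxyphenoxy)phenoxy]benzene-1,3-dicarboxylate | CCOC(=O)c1c(O)c(C(=O)OCC)c(O)c(Oc2cc(O)c(O)c(O)c2Oc3cc(O)c(O)c(O)c3)c1O
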